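# Proposed total synthesis of Sauriol A by twofold asymmetric hydrogenation of an achiral 1,4-diaryl-2,3-dimethylbutadiene

Compound numbers 1–10 are fixed as in the compound list and used throughout. Atoms of the target follow lignan numbering: ring A = C1–C6, ring B = C1′–C6′, chain C7–C8(–C9)–C8′(–C9′)–C7′.

## Analysis of the target

Sauriol A (10) is an 8–8′-linked dibenzylbutane lignan. Its open chain C7–C8(C9)–C8′(C9′)–C7′ is a 2,3-dimethylbutane-1,4-diyl unit that carries two identical 3,4-dihydroxy-5-methoxyphenyl rings (ring A at C7, ring B at C7′), and there is no ring besides the two arenes. The only stereocenters are C8 and C8′, both R. They are adjacent and related by a C2 axis through the midpoint of the C8–C8′ bond, so the halves ring A–C7–C8–C9 and ring B–C7′–C8′–C9′ are homotopic, and the diastereomer to be avoided, (R,S), is the meso compound. Each stereocenter carries only H, CH3, CH2Ar and the other stereocenter. No heteroatom or carbonyl group at C7, C8 or C9 can direct a reagent, allow an epimerisation or be used to correct a mistake, and whatever sets the centres must tell a methyl from an arylmethyl group. The feature on which the route is built is that each half, ring–C7–C8(C9), is a hydrogenated 1-aryl-2-methylethene. The chain C7–C8–C8′–C7′ with C9 and C9′ is therefore a flat, achiral 1,4-diaryl-2,3-dimethylbuta-1,3-diene in disguise, itself the head-to-head dimer of a 1-arylpropyne. The sensitive groups are the two catechols (hydroxyls at C3/C4 and C3′/C4′). They are oxidised to ortho-quinones by air in base and quench organometallic reagents, so they must stay masked until the end while the C5/C5′ methyl ethers survive the unmasking. The difficulty is economy rather than size: most ways of controlling C8 and C8′ put oxygen at C9/C9′ or C7/C7′ and then spend several steps removing it.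

## Retrosynthetic reasoning

**10 to 9.** The four phenolic O–H bonds are traced back to O–benzyl bonds. The cut is made here because free catechols cannot pass through organolithium, organozirconium or cationic iridium chemistry. Aryl benzyl ethers pass through all three and fall off at the end under neutral reductive conditions that touch neither the C5/C5′ methyl ethers nor C8/C8′. The forward reaction has to cleave four benzyl–oxygen bonds and nothing else.

**9 to 7 (key disconnection).** Four C–H bonds are removed: C7–H and C8–H in one half, C7′–H and C8′–H in the other. This leads by way of monoene 8 to the achiral (1E,3E)-diene 7. The cut is made at C–H and not at C–C because C8 and C8′ carry no functional group. A C–C bond-forming way of setting them would need an activating group at C9 or C7 that must be removed afterwards, whereas a hydrogen atom can be placed on a prochiral carbon with nothing left to remove. What is gained: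
- both stereocenters, which is all the stereochemistry of 10, arise in one operation from a precursor without any stereocenter;
- the aryl-substituted trisubstituted alkene is the substrate class for which hydrogenation catalysts that need no directing group are most dependable;
- the C2 axis means the catalyst meets the same alkene twice.

The forward reaction has to add both hydrogen atoms syn to the same enantioface of each double bond, 1,2 and not 1,4, without moving the double bonds and without touching the benzyl ethers.

**7 to two molecules of 5.** The central C8–C8′ bond of 7 is cut, which gives two identical molecules of arylpropyne 5. This cut is the one the symmetry axis suggests, and it is also the bond the presumed biosynthesis makes when two C6–C3 units are joined at C8 and C8′. The forward reaction is a reductive head-to-head dimerisation through zirconacyclopentadiene 6. It must join the methyl-bearing alkyne carbons, with the aryl groups next to the metal, and deliver both alkenes as E; ring formation and protonolysis with retention do the latter by mechanism. One step then assembles the whole C20 skeleton of the target.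

**5 to 1.** The methyl-capped triple bond of 5 is traced back through acetylide 4 and dibromoalkene 3 to the aldehyde carbon of 2, which becomes C7. C8 arrives in the olefination and C9 in the methylation. Aldehyde 2 is the bis(benzyl) ether of commercially available 1, which already carries the complete oxygenation pattern of rings A and B, so no aromatic substitution chemistry is needed.

## Alternatives that were turned down

**Alternative 1:** the textbook route through a trans-dibenzylbutyrolactone.
- Disconnection: the C7–C8 and C7′–C8′ bonds, one after the other, with C9 and C9′ carried at the carboxyl and carbinol oxidation levels.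
- Forward key step: trans-selective alkylation of the enolate of the enantioenriched (R)-β-(arylmethyl)butyrolactone A2 with the benzylic bromide A3 to give the (3R,4R)-lactone A1. Hydride reduction to the diol, twofold sulfonylation and a second hydride reduction then turn both C9 carbons into methyl groups.
- Reason for rejection: the stereocenters are made one at a time; the first needs its own asymmetric step just to reach A2; the C2 axis is not used; and the four operations after A1 only remove oxygen that the target never had. The count comes to roughly twice that of the chosen route. Its dimerising variant is kept only as the fallback for step 5.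

**Alternative 2:** biomimetic 8–8′ radical coupling.
- Disconnection: the C8–C8′ bond, cut homolytically.
- Forward key step: one-electron oxidation of the propenylphenol A4, coupling of two radicals at C8 and C8′ to the bis(quinone methide) A5, and twofold hydride reduction of A5 at C7 and C7′.
- Reason for rejection: the coupling has no element of absolute control (in the plant a protein supplies it) and little relative control, so A5 would form as a mixture of the racemic and meso forms. A5 is also prone to intramolecular trapping to tetrahydrofuran and aryltetralin skeletons, and 8–O–4′ coupling competes. A single enantiomer would need a resolution, which conflicts with the brief.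

**Alternative 3:** two-directional aryl–C7 coupling onto a chiral-pool C6 unit.
- Disconnection: both ring–C7 bonds.
- Forward key step: twofold copper-catalysed alkyl–aryl coupling of the (2S,3S)-bis(sulfonate) A6 with the aryl Grignard reagent A7.
- Reason for rejection: the key step sets no stereocenter; the configuration is bought, and A6 needs several steps from an expensive enantiopure diacid. A7 needs an aryl bromide with this oxygenation pattern that is not an article of commerce and would have to be made from 1 by discarding its aldehyde carbon. The electrophilic carbons of A6 are β-branched, which slows the substitution and favours elimination. Two multistep preparations would converge on a step that adds only two sp2–sp3 bonds.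

Key step: step 5

## Route

Assumption (a remark on the chemistry): tBu-PHOX stands for 4-tert-butyl-2-[2-(diphenylphosphanyl)phenyl]-4,5-dihydro-1,3-oxazole. Its (S) enantiomer is assigned to the (R,R) series by analogy with (E)-1,2-diarylpropenes; should the sense of induction be the opposite for diene 7, the (R) ligand would be used with no other change.

Step 1
Reactants: 1 3,4-dihydroxy-5-methoxybenzaldehyde (5-hydroxyvanillin)
Product: 2 3,4-bis(benzyloxy)-5-methoxybenzaldehyde
Conditions: BnBr (2.4 equiv), K2CO3 (3 equiv), DMF, 60 °C
Reagents that add atoms: benzyl bromide, BrCc1ccccc1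
Why: Williamson etherification of both catechol hydroxyls; the aldehyde is inert to carbonate, and benzyl ethers are chosen because they survive n-BuLi, the zirconocene and the cationic iridium hydride yet fall off under neutral hydrogenolysis at the end.

Step 2
Reactants: 2 3,4-bis(benzyloxy)-5-methoxybenzaldehyde
Product: 3 1,2-bis(benzyloxy)-5-(2,2-dibromoethenyl)-3-methoxybenzene
Conditions: CBr4 (2 equiv), PPh3 (4 equiv), CH2Cl2, 0 °C
Reagents that add atoms: carbon tetrabromide, BrC(Br)(Br)Br
Why: Ramirez dibromo-olefination (first half of the Corey–Fuchs sequence): the ylide Ph3P=CBr2 formed in the flask undergoes a Wittig reaction with the electron-rich aldehyde; no stereocenter is formed.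

Step 3
Reactants: 3 1,2-bis(benzyloxy)-5-(2,2-dibromoethenyl)-3-methoxybenzene
Product: 5 1,2-bis(benzyloxy)-3-methoxy-5-(prop-1-yn-1-yl)benzene, via lithium acetylide 4 (not isolated)
Conditions: n-BuLi (2.2 equiv), THF, −78 °C; then MeI (4 equiv), −78 to 25 °C
Reagents that add atoms: iodomethane, CI
Why: Second half of the Corey–Fuchs sequence: bromine–lithium exchange and Fritsch–Buttenberg–Wiechell 1,2-shift give the alkyne, the second equivalent of n-BuLi converts it into acetylide 4, and C-methylation gives the internal alkyne; aryl benzyl ethers tolerate n-BuLi at −78 °C.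

Step 4
Reactants: 5 1,2-bis(benzyloxy)-3-methoxy-5-(prop-1-yn-1-yl)benzene (two equivalents)
Product: 7 (1E,3E)-1,4-bis[3,4-bis(benzyloxy)-5-methoxyphenyl]-2,3-dimethylbuta-1,3-diene, via zirconacyclopentadiene 6 (not isolated)
Conditions: Cp2ZrCl2 (0.55 equiv), n-BuLi (1.1 equiv), THF, −78 °C; then 5, −78 to 25 °C; then 3 M HCl, 25 °C
Reagents that add atoms: none
Why: Zirconocene-mediated reductive homocoupling of an alkyne: Cp2ZrBu2 loses butane to give a zirconocene–butene complex (a source of divalent zirconium), which takes up two molecules of 5 by oxidative cyclisation. The aryl groups take the positions next to zirconium for electronic reasons, so the methyl-bearing carbons are joined (the future C8–C8′ bond). Protonolysis of both Zr–C bonds with retention fixes both double bonds as E.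

Step 5
Reactants: 7 (1E,3E)-1,4-bis[3,4-bis(benzyloxy)-5-methoxyphenyl]-2,3-dimethylbuta-1,3-diene
Product: 9 (2R,3R)-1,4-bis[3,4-bis(benzyloxy)-5-methoxyphenyl]-2,3-dimethylbutane, via monoene 8 (not isolated)
Conditions: H2 (50 bar), [Ir(cod)((S)-tBu-PHOX)]B[3,5-(CF3)2C6H3]4 (2 mol%), CH2Cl2, 25 °C
Reagents that add atoms: none
Why: This is an iridium-catalysed asymmetric hydrogenation of unfunctionalised trisubstituted aryl alkenes with a cationic P,N-ligated complex; the closest known reaction type is the hydrogenation of (E)-1-aryl-2-methylalkenes and of polyenes in which one catalyst sets several methyl-bearing centres in one operation. Under H2 the cod ligand is hydrogenated off, the resulting iridium dihydride binds one C=C of 7 through the enantioface dictated by the tert-butyl group of the oxazoline, and migratory insertion followed by C–H reductive elimination delivers both hydrogen atoms syn to that face to give monoene 8, which re-enters the same cycle. No ring is closed. C8 is set in the first addition and C8′ in the second, each by the catalyst: the two alkenes of 7 are homotopic, both E, and present the same pattern of aryl, hydrogen and methyl to the metal, so the same face should be chosen twice and the C2-symmetric (R,R) product should result rather than the meso one. In 8 the allylic stereocenter carries a methyl and an arylmethyl group of similar size, and the vinylic hydrogen cis to it offers no A(1,3) conformational lock, so the substrate bias is expected to be weak and overridden by the catalyst. Because the wrong enantiomer would need two wrong additions, errors should be diverted mainly into the meso diastereomer, a different compound that can be removed, so the enantiomeric purity of 9 should exceed the intrinsic selectivity of one addition. The step also needs 1,2- rather than 1,4-addition and no double bond migration, which is the normal course for a catalyst that binds one alkene at a time. It also needs intact benzyl ethers, which a homogeneous iridium hydride does not cleave.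

Step 6
Reactants: 9 (2R,3R)-1,4-bis[3,4-bis(benzyloxy)-5-methoxyphenyl]-2,3-dimethylbutane
Product: 10 Sauriol A, 5,5′-[(2R,3R)-2,3-dimethylbutane-1,4-diyl]bis(3-methoxybenzene-1,2-diol)
Conditions: H2 (1 atm), Pd/C (10% palladium on carbon), EtOAc–MeOH, 25 °C, degassed solvents
Reagents that add atoms: none
Why: Hydrogenolysis of the four aryl benzyl ethers; the aryl methyl ethers and the saturated chain are inert, and C8/C8′ carry neither an acidic nor a benzylic hydrogen, so the configuration is retained.

## Compound list

In 6 the cyclopentadienyl rings are drawn sigma-bonded for the line notation.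

1 | 3,4-dihydroxy-5-methoxybenzaldehyde (5-hydroxyvanillin) | COc1cc(C=O)cc(O)c1O | starting material
2 | 3,4-bis(benzyloxy)-5-methoxybenzaldehyde | COc1cc(C=O)cc(OCc2ccccc2)c1OCc1ccccc1 | intermediate
3 | 1,2-bis(benzyloxy)-5-(2,2-dibromoethenyl)-3-methoxybenzene | COc1cc(C=C(Br)Br)cc(OCc2ccccc2)c1OCc1ccccc1 | intermediate
4 | lithium [3,4-bis(benzyloxy)-5-methoxyphenyl]acetylide | COc1cc(C#C[Li])cc(OCc2ccccc2)c1OCc1ccccc1 | intermediate
5 | 1,2-bis(benzyloxy)-3-methoxy-5-(prop-1-yn-1-yl)benzene | COc1cc(C#CC)cc(OCc2ccccc2)c1OCc1ccccc1 | intermediate
6 | 2,5-bis[3,4-bis(benzyloxy)-5-methoxyphenyl]-1,1-bis(cyclopentadienyl)-3,4-dimethyl-1-zirconacyclopenta-2,4-diene | CC1=C(c2cc(OC)c(OCc3ccccc3)c(OCc3ccccc3)c2)[Zr](C2C=CC=C2)(C2C=CC=C2)C(c2cc(OC)c(OCc3ccccc3)c(OCc3ccccc3)c2)=C1C | intermediate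
7 | (1E,3E)-1,4-bis[3,4-bis(benzyloxy)-5-methoxyphenyl]-2,3-dimethylbuta-1,3-diene | COc1cc(/C=C(\C)/C(C)=C/c2cc(OC)c(OCc3ccccc3)c(OCc3ccccc3)c2)cc(OCc2ccccc2)c1OCc1ccccc1 | intermediate
8 | (1E,3R)-1,4-bis[3,4-bis(benzyloxy)-5-methoxyphenyl]-2,3-dimethylbut-1-ene | COc1cc(/C=C(\C)[C@H](C)Cc2cc(OC)c(OCc3ccccc3)c(OCc3ccccc3)c2)cc(OCc2ccccc2)c1OCc1ccccc1 | intermediate
9 | (2R,3R)-1,4-bis[3,4-bis(benzyloxy)-5-methoxyphenyl]-2,3-dimethylbutane | COc1cc(C[C@@H](C)[C@H](C)Cc2cc(OC)c(OCc3ccccc3)c(OCc3ccccc3)c2)cc(OCc2ccccc2)c1OCc1ccccc1 | intermediate
10 | Sauriol A, 5,5′-[(2R,3R)-2,3-dimethylbutane-1,4-diyl]bis(3-methoxybenzene-1,2-diol) | COc1cc(C[C@@H](C)[C@H](C)Cc2cc(O)c(O)c(OC)c2)cc(O)c1O | target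

## Step count and risk

Total step count: 6. Longest linear sequence: 6 (both halves come from the same compound 5).

**Step 5 (key step).** Most likely to go wrong:
- loss of catalyst control in the second addition, where the stereocenter of monoene 8 could oppose the catalyst and divert material into the meso diastereomer, which may be hard to separate from 9;
- 1,4-addition or double bond migration to a tetrasubstituted alkene that this catalyst class reduces only sluggishly, so the reaction stalls;
- slow turnover with a crowded, electron-rich diene.

Fallback (sets out from 2, returns at 9): an auxiliary-controlled oxidative enolate dimerisation, which makes the C8–C8′ bond and both centres with carbonyl groups at C9/C9′ and then removes the oxygen. Aldehyde 2 would be condensed with diethyl {2-[(4S)-4-benzyl-2-oxo-1,3-oxazolidin-3-yl]-2-oxoethyl}phosphonate (LiCl, i-Pr2NEt, MeCN; Horner–Wadsworth–Emmons reaction) to give the enoyl imide (4S)-4-benzyl-3-[(2E)-3-(3,4-bis(benzyloxy)-5-methoxyphenyl)prop-2-enoyl]-1,3-oxazolidin-2-one F1. Homogeneous hydrogenation of the conjugated alkene (H2, RhCl(PPh3)3), which leaves the benzyl ethers alone, would give the saturated imide (4S)-4-benzyl-3-[3-(3,4-bis(benzyloxy)-5-methoxyphenyl)propanoyl]-1,3-oxazolidin-2-one F2. Its lithium enolate (LDA, THF, −78 °C) would be dimerised oxidatively with CuCl2 to the (2R,3R)-2,3-bis(arylmethyl)succinyl bis-imide F3, each enolate reacting on the face away from the 4-benzyl group as in alkylations. LiBH4 would release the auxiliary and give (2R,3R)-2,3-bis[3,4-bis(benzyloxy)-5-methoxybenzyl]butane-1,4-diol F4. MsCl and Et3N would give the bis(methanesulfonate) F5, and LiAlH4 in THF would replace both sulfonates by hydride to give 9.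

**Step 4.** Most likely to go wrong: regiochemical leakage in the oxidative cyclisation (one aryl group ending up remote from zirconium), which would give an unsymmetrical diene isomer, and incomplete coupling that leaves a mono-alkyne complex and, after the acid quench, a simple alkene. Fallback (sets out from 5, returns at 7): copper-catalysed syn hydroboration of 5 (CuCl, a triarylphosphine, NaOt-Bu, B2pin2, MeOH, THF) should place boron on the methyl-bearing carbon and give (Z)-2-[1-(3,4-bis(benzyloxy)-5-methoxyphenyl)prop-1-en-2-yl]-4,4,5,5-tetramethyl-1,3,2-dioxaborolane F6. Oxidative homocoupling of F6 (Pd(OAc)2, O2, K2CO3, aqueous DMF), with retention at both alkenyl carbons, would give 7.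

**Step 3.** Most likely to go wrong: incomplete C-methylation of acetylide 4 in THF at low temperature, which would leave terminal alkyne, and competing metalation at a benzylic OCH2 position by excess n-BuLi. Fallback (sets out from 2, returns at 5): Seyferth–Gilbert homologation of 2 with dimethyl (1-diazo-2-oxopropyl)phosphonate (K2CO3, MeOH), which needs no organolithium, would give 1,2-bis(benzyloxy)-5-ethynyl-3-methoxybenzene F7. Deprotonation with LiN(SiMe3)2 and methylation with MeI in THF–DMPU would give 5.

**Step 6.** Most likely to go wrong: stalling after partial debenzylation as the free catechols bind the palladium surface, and autoxidation of the catechols to ortho-quinones during filtration and concentration. Fallback (sets out from 9, returns at 10): non-reductive Lewis acid debenzylation with BCl3 and pentamethylbenzene as cation scavenger in CH2Cl2 at −78 °C, which spares aryl methyl ethers at that temperature, with an acidic work-up that keeps the catechols protonated. No new compound is made on this way (F0).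

## Further compounds

F1 | step 5 | (4S)-4-benzyl-3-[(2E)-3-(3,4-bis(benzyloxy)-5-methoxyphenyl)prop-2-enoyl]-1,3-oxazolidin-2-one | O=C(/C=C/c1cc(OC)c(OCc2ccccc2)c(OCc2ccccc2)c1)N1[C@@H](Cc2ccccc2)COC1=O
F2 | step 5 | (4S)-4-benzyl-3-[3-(3,4-bis(benzyloxy)-5-methoxyphenyl)propanoyl]-1,3-oxazolidin-2-one | O=C(CCc1cc(OC)c(OCc2ccccc2)c(OCc2ccccc2)c1)N1[C@@H](Cc2ccccc2)COC1=O
F3 | step 5 | (4S,4′S)-3,3′-{(2R,3R)-2,3-bis[3,4-bis(benzyloxy)-5-methoxybenzyl]butanedioyl}bis(4-benzyl-1,3-oxazolidin-2-one) | O=C1OC[C@H](Cc2ccccc2)N1C(=O)[C@H](Cc1cc(OC)c(OCc2ccccc2)c(OCc2ccccc2)c1)[C@@H](Cc1cc(OC)c(OCc2ccccc2)c(OCc2ccccc2)c1)C(=O)N1[C@@H](Cc2ccccc2)COC1=O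
F4 | step 5 | (2R,3R)-2,3-bis[3,4-bis(benzyloxy)-5-methoxybenzyl]butane-1,4-diol | OC[C@H](Cc1cc(OC)c(OCc2ccccc2)c(OCc2ccccc2)c1)[C@@H](Cc1cc(OC)c(OCc2ccccc2)c(OCc2ccccc2)c1)CO
F5 | step 5 | (2R,3R)-2,3-bis[3,4-bis(benzyloxy)-5-methoxybenzyl]butane-1,4-diyl dimethanesulfonate | CS(=O)(=O)OC[C@H](Cc1cc(OC)c(OCc2ccccc2)c(OCc2ccccc2)c1)[C@@H](Cc1cc(OC)c(OCc2ccccc2)c(OCc2ccccc2)c1)COS(C)(=O)=O
F6 | step 4 | (Z)-2-[1-(3,4-bis(benzyloxy)-5-methoxyphenyl)prop-1-en-2-yl]-4,4,5,5-tetramethyl-1,3,2-dioxaborolane | COc1cc(/C=C(\C)B2OC(C)(C)C(C)(C)O2)cc(OCc2ccccc2)c1OCc1ccccc1
F7 | step 3 | 1,2-bis(benzyloxy)-5-ethynyl-3-methoxybenzene | COc1cc(C#C)cc(OCc2ccccc2)c1OCc1ccccc1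
F0 | step 6 | none | none
A1 | alternative 1 | (3R,4R)-3,4-bis[3,4-bis(benzyloxy)-5-methoxybenzyl]oxolan-2-one | O=C1OC[C@H](Cc2cc(OC)c(OCc3ccccc3)c(OCc3ccccc3)c2)[C@H]1Cc1cc(OC)c(OCc2ccccc2)c(OCc2ccccc2)c1
A2 | alternative 1 | (4R)-4-[3,4-bis(benzyloxy)-5-methoxybenzyl]oxolan-2-one | O=C1OC[C@H](Cc2cc(OC)c(OCc3ccccc3)c(OCc3ccccc3)c2)C1
A3 | alternative 1 | 1,2-bis(benzyloxy)-5-(bromomethyl)-3-methoxybenzene | COc1cc(CBr)cc(OCc2ccccc2)c1OCc1ccccc1
A4 | alternative 2 | (E)-2-(benzyloxy)-6-methoxy-4-(prop-1-en-1-yl)phenol | C/C=C/c1cc(OC)c(O)c(OCc2ccccc2)c1
A5 | alternative 2 | 4,4′-(2,3-dimethylbutane-1,4-diylidene)bis[2-(benzyloxy)-6-methoxycyclohexa-2,5-dien-1-one], configuration at the two methine carbons and at the exocyclic alkenes not controlled | COC1=CC(=CC(C)C(C)C=C2C=C(OC)C(=O)C(OCc3ccccc3)=C2)C=C(OCc2ccccc2)C1=O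
A6 | alternative 3 | (2S,3S)-2,3-dimethylbutane-1,4-diyl bis(4-methylbenzenesulfonate) | Cc1ccc(cc1)S(=O)(=O)OC[C@@H](C)[C@H](C)COS(=O)(=O)c1ccc(C)cc1
A7 | alternative 3 | [3,4-bis(benzyloxy)-5-methoxyphenyl]magnesium bromide | COc1cc([Mg]Br)cc(OCc2ccccc2)c1OCc1ccccc1
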